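**Retrosynthetic overview**
- Target ⇒ protected isoflavan (one BCl3 operation frees 4'-OH and the 7-OH ortho to CHO) ⇒ C3–C4 disconnection: a (3R)-3-aryl-2,3,4,5-tetrahydro-1,4-benzoxazepine with an NH between C3 and C4, whose seven-membered O,N-ring contracts to the six-membered chroman ring by loss of N2 (nitrogen deletion).
- Enabling feature: in the dihydropyran ring, C4 is benzylic to ring A (bonded to C4a) and C3 is benzylic to ring B (bonded to C1'). An NH placed between them is flanked by two benzylic carbons, which is what isodiazene N2 extrusion and radical recombination need.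
- Benzoxazepine ⇒ C2-symmetric 2-hydroxy-4,6-dimethoxyisophthalaldehyde + (R)-N-Boc-arylglycinol, joined by Mitsunobu (O1–C2) and cyclising reductive amination (N–C4). One CHO becomes C4; its twin stays as the C8 aldehyde and later marks the ortho OMe for cleavage.
- Arylglycinol ⇒ Sharpless aminohydroxylation of an 8-vinyl-2,2-dimethylchromene (sets C3) ⇒ propargyl-ether Claisen/oxa-6π annulation on 4-benzyloxysalicylaldehyde.
- Ring order: B-ring dimethylpyran first, then the 1,4-benzoxazepine, then ring contraction to the chroman.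

Key step: step 8

Remark: the given SMILES is the (3R)-isoflavan; chroman numbering (O1, C2, C3, C4, C4a–C8a) and B-ring numbering (C1'–C6') are used throughout.

**Step 1**
Reactants: 1 4-(benzyloxy)-2-hydroxybenzaldehyde; 2 3-chloro-3-methylbut-1-yne
Product: 3 4-(benzyloxy)-2-[(2-methylbut-3-yn-2-yl)oxy]benzaldehyde
Conditions: DBU, CuCl2·2H2O (1 mol %), MeCN, 0 °C to rt
Reagents that add atoms: none
Why: Copper-catalysed O-propargylation of the only free phenol with a tertiary propargylic chloride (Williamson-type etherification via a copper acetylide) is a standard entry to aryl 1,1-dimethylpropargyl ethers.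

**Step 2**
Reactants: 3 4-(benzyloxy)-2-[(2-methylbut-3-yn-2-yl)oxy]benzaldehyde
Product: 6 5-(benzyloxy)-2,2-dimethyl-2H-chromene-8-carbaldehyde, via allenylphenol 4 (not isolated), via dienone 5 (not isolated)
Conditions: N,N-diethylaniline, 190 °C
Reagents that add atoms: none
Why: The aromatic propargyl Claisen rearrangement can only reach the free ortho carbon between the two oxygens (the other ortho position carries CHO); tautomerisation gives 4, a 1,5-hydrogen shift gives 5, and oxa-6π electrocyclisation should close the 2,2-dimethyl-2H-pyran regiospecifically.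

**Step 3**
Reactants: 6 5-(benzyloxy)-2,2-dimethyl-2H-chromene-8-carbaldehyde
Product: 7 5-(benzyloxy)-8-ethenyl-2,2-dimethyl-2H-chromene
Conditions: Ph3PCH3Br, KOtBu, THF, 0 °C to rt
Reagents that add atoms: methyltriphenylphosphonium bromide, C[P+](c1ccccc1)(c1ccccc1)c1ccccc1.[Br-]
Why: Wittig methylenation of the aryl aldehyde should give the terminal styrene needed for aminohydroxylation and leaves the chromene alkene and benzyl ether untouched.

**Step 4**
Reactants: 7 5-(benzyloxy)-8-ethenyl-2,2-dimethyl-2H-chromene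
Product: 8 tert-butyl N-[(1R)-1-[5-(benzyloxy)-2,2-dimethyl-2H-chromen-8-yl]-2-hydroxyethyl]carbamate
Conditions: BocNH2, t-BuOCl, NaOH, K2OsO2(OH)4 (4 mol %), (DHQD)2PHAL (5 mol %), n-PrOH/H2O 1:1, 0 °C
Reagents that add atoms: tert-butyl carbamate, NC(=O)OC(C)(C)C; water, O
Why: In this Sharpless asymmetric aminohydroxylation the (DHQD)2PHAL–osmium catalyst should add N and O suprafacially to the terminal styrene from the face that gives the (R)-benzylic carbamate (the sense known for styrenes with this ligand, N preferring the benzylic carbon in n-PrOH/water), while the hindered cis-disubstituted chromene alkene reacts far more slowly.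

**Step 5**
Reactants: 9 2-hydroxy-4,6-dimethoxybenzaldehyde
Product: 10 2-hydroxy-4,6-dimethoxybenzene-1,3-dicarbaldehyde
Conditions: Cl2CHOMe, TiCl4, CH2Cl2, 0 °C to rt; then aq. HCl
Reagents that add atoms: dichloromethyl methyl ether, COC(Cl)Cl; water, O
Why: Rieche formylation (Friedel–Crafts attack of the TiCl4-activated dichloromethyl ether, hydrolysis on work-up) is directed by the titanium phenoxide to the ortho carbon C3, which is also ortho and para to a methoxy group, and should give the C2-symmetric dialdehyde.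

**Step 6**
Reactants: 10 2-hydroxy-4,6-dimethoxybenzene-1,3-dicarbaldehyde; 8 tert-butyl N-[(1R)-1-[5-(benzyloxy)-2,2-dimethyl-2H-chromen-8-yl]-2-hydroxyethyl]carbamate
Product: 11 tert-butyl N-[(1R)-1-[5-(benzyloxy)-2,2-dimethyl-2H-chromen-8-yl]-2-(2,6-diformyl-3,5-dimethoxyphenoxy)ethyl]carbamate
Conditions: PPh3, DIAD, THF, 0 °C to rt
Reagents that add atoms: none
Why: Mitsunobu etherification should join the acidic, doubly chelated phenol of 10 (a good pronucleophile) to the primary hydroxyl of 8 by SN2 at CH2, so the neighbouring carbamate-bearing stereocentre is not touched.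

**Step 7**
Reactants: 11 tert-butyl N-[(1R)-1-[5-(benzyloxy)-2,2-dimethyl-2H-chromen-8-yl]-2-(2,6-diformyl-3,5-dimethoxyphenoxy)ethyl]carbamate
Product: 14 (3R)-3-[5-(benzyloxy)-2,2-dimethyl-2H-chromen-8-yl]-6,8-dimethoxy-2,3,4,5-tetrahydro-1,4-benzoxazepine-9-carbaldehyde, via primary amine 12 (not isolated), via cyclic imine 13 (not isolated)
Conditions: TMSOTf, 2,6-lutidine, CH2Cl2, 0 °C; MeOH; then NaBH(OAc)3, AcOH, ClCH2CH2Cl, rt
Reagents that add atoms: none
Why: Silyl-triflate cleavage of the Boc group under buffered, non-protic conditions spares the chromene; the freed amine 12 should condense intramolecularly with either of the two equivalent ortho formyl groups to the seven-membered imine 13 (which desymmetrises ring A), and NaBH(OAc)3 reduces the iminium ion but not the remaining electron-rich, hindered aryl aldehyde (reductive amination).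

**Step 8**
Reactants: 14 (3R)-3-[5-(benzyloxy)-2,2-dimethyl-2H-chromen-8-yl]-6,8-dimethoxy-2,3,4,5-tetrahydro-1,4-benzoxazepine-9-carbaldehyde
Product: 17 (3R)-3-[5-(benzyloxy)-2,2-dimethyl-2H-chromen-8-yl]-5,7-dimethoxy-3,4-dihydro-2H-chromene-8-carbaldehyde, via isodiazene 15 (not isolated), via benzylic diradical 16 (not isolated)
Conditions: N-(benzyloxy)-N-(pivaloyloxy)-4-(trifluoromethyl)benzamide (1.5 equiv), THF, 45 °C
Reagents that add atoms: none
Why: The secondary amine attacks the nitrogen of the anomeric amide with loss of pivalate, reductive elimination of benzyl 4-(trifluoromethyl)benzoate gives isodiazene 15, and 15 expels N2 to the singlet diradical 16, which collapses to the C3–C4 bond. The closest known reaction type is the nitrogen deletion of dibenzylic secondary amines with this reagent, together with the stereoretentive isodiazene contraction of 2-arylpyrrolidines to cyclobutanes. The six-membered dihydropyran ring is closed by radical–radical recombination of the two benzylic termini, i.e. the seven-membered 1,4-oxazepine ring contracts by extrusion of its nitrogen. No new stereocentre is formed: C3 should be carried over with retention, because the C4 radical is born about 2.4 Å away on the face that nitrogen occupied and collapse to the strain-free ring should outrun rotation about C2–C3. The step needs recombination to win over β-scission of the C2–O1 bond and over hydrazone or tetrazene formation; this is secured by both carbons flanking nitrogen being benzylic (ring A at C4, ring B at C3) and by the aryl-ether tether that holds the two radicals together. The aldehyde, benzyl ether, methyl ethers and chromene alkene should be inert to the reagent at 45 °C.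

**Step 9**
Reactants: 17 (3R)-3-[5-(benzyloxy)-2,2-dimethyl-2H-chromen-8-yl]-5,7-dimethoxy-3,4-dihydro-2H-chromene-8-carbaldehyde
Product: 18 (3R)-7-hydroxy-3-(5-hydroxy-2,2-dimethyl-2H-chromen-8-yl)-5-methoxy-3,4-dihydro-2H-chromene-8-carbaldehyde
Conditions: BCl3, pentamethylbenzene, CH2Cl2, −78 to −20 °C; then MeOH, aq. NaHCO3
Reagents that add atoms: none
Why: Boron trichloride should cleave the benzyl ether at low temperature (benzyl cation trapped by pentamethylbenzene) and, through the six-membered boron chelate with the formyl group, selectively the ortho methoxy group at C7, whereas the non-chelated C5 methoxy group, the β-branched ring ether O1–C2 and the chromene are expected to survive (chelation-controlled Lewis-acid dealkylation).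

**Compound list**
1 | 4-(benzyloxy)-2-hydroxybenzaldehyde | O=Cc1ccc(OCc2ccccc2)cc1O | starting material
2 | 3-chloro-3-methylbut-1-yne | C#CC(C)(C)Cl | starting material
3 | 4-(benzyloxy)-2-[(2-methylbut-3-yn-2-yl)oxy]benzaldehyde | O=Cc1ccc(OCc2ccccc2)cc1OC(C)(C)C#C | intermediate
4 | 4-(benzyloxy)-2-hydroxy-3-(3-methylbuta-1,2-dien-1-yl)benzaldehyde (allenylphenol, not isolated) | O=Cc1ccc(OCc2ccccc2)c(C=C=C(C)C)c1O | intermediate
5 | 4-(benzyloxy)-5-[(Z)-3-methylbut-2-en-1-ylidene]-6-oxocyclohexa-1,3-diene-1-carbaldehyde (dienone, not isolated) | O=CC1=CC=C(OCc2ccccc2)/C(=C/C=C(C)C)C1=O | intermediate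
6 | 5-(benzyloxy)-2,2-dimethyl-2H-chromene-8-carbaldehyde | O=Cc1ccc(OCc2ccccc2)c2C=CC(C)(C)Oc12 | intermediate
7 | 5-(benzyloxy)-8-ethenyl-2,2-dimethyl-2H-chromene | C=Cc1ccc(OCc2ccccc2)c2C=CC(C)(C)Oc12 | intermediate
8 | tert-butyl N-[(1R)-1-[5-(benzyloxy)-2,2-dimethyl-2H-chromen-8-yl]-2-hydroxyethyl]carbamate | CC(C)(C)OC(=O)N[C@H](c1ccc(OCc2ccccc2)c2C=CC(C)(C)Oc12)CO | intermediate
9 | 2-hydroxy-4,6-dimethoxybenzaldehyde | COc1cc(O)c(C=O)c(OC)c1 | starting material
10 | 2-hydroxy-4,6-dimethoxybenzene-1,3-dicarbaldehyde | COc1cc(OC)c(C=O)c(O)c1C=O | intermediate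
11 | tert-butyl N-[(1R)-1-[5-(benzyloxy)-2,2-dimethyl-2H-chromen-8-yl]-2-(2,6-diformyl-3,5-dimethoxyphenoxy)ethyl]carbamate | CC(C)(C)OC(=O)N[C@H](c1ccc(OCc2ccccc2)c2C=CC(C)(C)Oc12)COc1c(C=O)c(OC)cc(OC)c1C=O | intermediate
12 | 2-[(2R)-2-amino-2-[5-(benzyloxy)-2,2-dimethyl-2H-chromen-8-yl]ethoxy]-4,6-dimethoxybenzene-1,3-dicarbaldehyde (not isolated) | N[C@H](c1ccc(OCc2ccccc2)c2C=CC(C)(C)Oc12)COc1c(C=O)c(OC)cc(OC)c1C=O | intermediate
13 | (3R)-3-[5-(benzyloxy)-2,2-dimethyl-2H-chromen-8-yl]-6,8-dimethoxy-2,3-dihydro-1,4-benzoxazepine-9-carbaldehyde (cyclic imine, not isolated) | O=Cc1c(OC)cc(OC)c2C=N[C@H](c3ccc(OCc4ccccc4)c4C=CC(C)(C)Oc34)COc12 | intermediate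
14 | (3R)-3-[5-(benzyloxy)-2,2-dimethyl-2H-chromen-8-yl]-6,8-dimethoxy-2,3,4,5-tetrahydro-1,4-benzoxazepine-9-carbaldehyde | O=Cc1c(OC)cc(OC)c2CN[C@H](c3ccc(OCc4ccccc4)c4C=CC(C)(C)Oc34)COc12 | intermediate
15 | isodiazene (1,1-diazene at N4) of 14 (not isolated) | O=Cc1c(OC)cc(OC)c2C[N+](=[N-])[C@H](c3ccc(OCc4ccccc4)c4C=CC(C)(C)Oc34)COc12 | intermediate
16 | singlet benzylic 1,6-diradical (CH2 radical on ring A, CH radical α to ring B; C3 planar, its ring-face memory cannot be written in SMILES; not isolated) | O=Cc1c(OC)cc(OC)c([CH2])c1OC[CH]c1ccc(OCc2ccccc2)c2C=CC(C)(C)Oc12 | intermediate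
17 | (3R)-3-[5-(benzyloxy)-2,2-dimethyl-2H-chromen-8-yl]-5,7-dimethoxy-3,4-dihydro-2H-chromene-8-carbaldehyde | O=Cc1c(OC)cc(OC)c2C[C@H](c3ccc(OCc4ccccc4)c4C=CC(C)(C)Oc34)COc12 | intermediate
18 | (3R)-7-hydroxy-3-(5-hydroxy-2,2-dimethyl-2H-chromen-8-yl)-5-methoxy-3,4-dihydro-2H-chromene-8-carbaldehyde | COc1cc(O)c(C=O)c2c1C[C@H](c1ccc(O)c3c1OC(C)(C)C=C3)CO2 | target

**Step count and risks**
Total step count: 9. Longest linear sequence: 8 steps (steps 1, 2, 3, 4, 6, 7, 8, 9 from compound 1); step 5 is a one-step side branch.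

Steps most likely to fail:

1. Step 8 (nitrogen deletion). The configuration at C3 may erode if the benzylic diradical lives long enough to rotate about C2–C3 before it couples, and the diradical may fragment by β-scission of the C2–O1 bond. The fallback forms C3–C4 by closed-shell chemistry with no radical at C3; it sets out from 6 and 10 and returns to the route at 17. Aldehyde 6 would be homologated with (methoxymethyl)triphenylphosphonium chloride/KHMDS to the enol ether 5-(benzyloxy)-8-[(E)-2-methoxyethenyl]-2,2-dimethyl-2H-chromene F1 (an E/Z mixture is acceptable). Dialdehyde 10 would be mono-reduced (NaBH4, 0.3 equiv, THF/MeOH, −40 °C) to 2-hydroxy-3-(hydroxymethyl)-4,6-dimethoxybenzaldehyde F2. A chiral BINOL-derived phosphoric acid (enantiomer chosen for 3R; 4 Å sieves, toluene) would dehydrate F2 to the o-quinone methide 2,4-dimethoxy-5-methylidene-6-oxocyclohexa-1,3-diene-1-carbaldehyde F3. F3 should undergo an inverse-electron-demand oxa-Diels–Alder reaction with F1 (CH2 terminus to the aryl-bearing carbon) to give the 2-methoxyisoflavan (3R)-3-[5-(benzyloxy)-2,2-dimethyl-2H-chromen-8-yl]-2,5,7-trimethoxy-3,4-dihydro-2H-chromene-8-carbaldehyde F4 (both C2 epimers). Ionic reduction of the anomeric methoxy group (Et3SiH, BF3·OEt2, CH2Cl2, −78 °C) would then give 17.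

2. Step 4 (aminohydroxylation). Nitrogen may be delivered to the terminal instead of the benzylic carbon, the chromene alkene may be osmylated competitively, and the hypochlorite may chlorinate the electron-rich ring. The fallback uses auxiliary-controlled C–C bond formation instead of alkene difunctionalisation; it sets out from 6 and returns at 8. Condensation of 6 with (R)-tert-butanesulfinamide (Ti(OEt)4, THF) would give the sulfinyl imine (R)-N-[(E)-[5-(benzyloxy)-2,2-dimethyl-2H-chromen-8-yl]methylidene]-2-methylpropane-2-sulfinamide F5. Addition of the hydroxymethyl-anion equivalent (isopropoxydimethylsilyl)methylmagnesium chloride in CH2Cl2 (chelated chair transition state, Si-face attack) should give (R)-N-[(1R)-1-[5-(benzyloxy)-2,2-dimethyl-2H-chromen-8-yl]-2-[dimethyl(propan-2-yloxy)silyl]ethyl]-2-methylpropane-2-sulfinamide F6. Tamao–Fleming oxidation (H2O2, KF, KHCO3, THF/MeOH) would give the N-sulfinyl amino alcohol (R)-N-[(1R)-1-[5-(benzyloxy)-2,2-dimethyl-2H-chromen-8-yl]-2-hydroxyethyl]-2-methylpropane-2-sulfinamide F7. Brief HCl/MeOH at 0 °C would release (2R)-2-amino-2-[5-(benzyloxy)-2,2-dimethyl-2H-chromen-8-yl]ethan-1-ol F8, and Boc2O/Et3N would give 8.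

3. Step 5 (second formylation). The CHO-deactivated ring may react sluggishly, and the electrophile may enter at C5 (para to OH, between the two methoxy groups) instead of C3. The fallback replaces Friedel–Crafts formylation by phenoxide-directed hydroxymethylation/hydride transfer; it sets out from 9 and returns at 10. In the Casnati–Skattebøl ortho-formylation (MgCl2, Et3N, paraformaldehyde, MeCN, reflux) formaldehyde is delivered within the magnesium phenoxide chelate and can only reach the carbon ortho to the phenol. No new isolated compound is involved.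

**Further compounds**
F1 | step 8 | 5-(benzyloxy)-8-[(E)-2-methoxyethenyl]-2,2-dimethyl-2H-chromene | CO/C=C/c1ccc(OCc2ccccc2)c2C=CC(C)(C)Oc12
F2 | step 8 | 2-hydroxy-3-(hydroxymethyl)-4,6-dimethoxybenzaldehyde | COc1cc(OC)c(C=O)c(O)c1CO
F3 | step 8 | 2,4-dimethoxy-5-methylidene-6-oxocyclohexa-1,3-diene-1-carbaldehyde | C=C1C(=O)C(C=O)=C(OC)C=C1OC
F4 | step 8 | (3R)-3-[5-(benzyloxy)-2,2-dimethyl-2H-chromen-8-yl]-2,5,7-trimethoxy-3,4-dihydro-2H-chromene-8-carbaldehyde (C2 epimers) | O=Cc1c(OC)cc(OC)c2C[C@H](c3ccc(OCc4ccccc4)c4C=CC(C)(C)Oc34)C(OC)Oc12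
F5 | step 4 | (R)-N-[(E)-[5-(benzyloxy)-2,2-dimethyl-2H-chromen-8-yl]methylidene]-2-methylpropane-2-sulfinamide | CC(C)(C)[S@@](=O)/N=C/c1ccc(OCc2ccccc2)c2C=CC(C)(C)Oc12
F6 | step 4 | (R)-N-[(1R)-1-[5-(benzyloxy)-2,2-dimethyl-2H-chromen-8-yl]-2-[dimethyl(propan-2-yloxy)silyl]ethyl]-2-methylpropane-2-sulfinamide | CC(C)(C)[S@@](=O)N[C@H](c1ccc(OCc2ccccc2)c2C=CC(C)(C)Oc12)C[Si](C)(C)OC(C)C
F7 | step 4 | (R)-N-[(1R)-1-[5-(benzyloxy)-2,2-dimethyl-2H-chromen-8-yl]-2-hydroxyethyl]-2-methylpropane-2-sulfinamide | CC(C)(C)[S@@](=O)N[C@H](c1ccc(OCc2ccccc2)c2C=CC(C)(C)Oc12)CO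
F8 | step 4 | (2R)-2-amino-2-[5-(benzyloxy)-2,2-dimethyl-2H-chromen-8-yl]ethan-1-ol | N[C@H](c1ccc(OCc2ccccc2)c2C=CC(C)(C)Oc12)CO
F0 | step 5 | none | none
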